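What stood out in the earlier runs was a leftover: starting material that had gone but had not yet come out as target.

| flask | starting material | partner | free catalyst | remark | time |
|---|---|---|---|---|---|
| spring | 0.50 M | 1 equiv | 7 mol% | run made earlier |  |
| midnight | 0.50 M | 1 equiv | 10 mol% | run made earlier |  |
| summer | 0.75 M | 1 equiv | 14 mol% | run made earlier |  |
| flask | 0.50 M | 1.00 equiv | 14 mol% |  | 15 min |

| run | time / min | starting material / % | target / % |
|---|---|---|---|
| spring | 0.500 | 98 | 2 |
| spring | 1.33 | 95 | 0 |
| spring | 2.50 | 93 | 1 |
| spring | 4.00 | 94 | 4 |
| spring | 5.00 | 92 | 7 |
| spring | 8.00 | 87 | 8 |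
| spring | 10.0 | 83 | 14 |
| midnight | 1.33 | 98 | 1 |
| midnight | 2.50 | 91 | 1 |
| midnight | 4.00 | 91 | 4 |
| midnight | 5.00 | 85 | 8 |
| midnight | 6.00 | 83 | 10 |
| midnight | 8.00 | 81 | 11 |
| midnight | 10.0 | 80 | 17 |
| summer | 0.833 | 90 | 0 |
| summer | 2.50 | 88 | 2 |
| summer | 4.00 | 82 | 9 |
| summer | 6.00 | 76 | 13 |
| summer | 10.0 | 68 | 25 |

(readings scatter by 1.5 percentage points)

- part of the starting material that has reacted at 15 min
- share of the unused partner that is free and not bound as idle adduct, at 15 min

- what is said of released group includes idle adduct
- candidate steps: starting material + free catalyst -> catalyst intermediate A; partner + catalyst intermediate A -> catalyst intermediate B; catalyst intermediate B -> released group + catalyst intermediate C; catalyst intermediate C <-> free catalyst + target; partner + released group <-> idle adduct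
- the earlier runs do not show how much of partner is bound; that part of a forecast is a guess

I read the time scales from the summer run, fastest first. By 0.833 min starting material was already down to 90% with target at 0%, so the catalyst had taken up material before any product showed. Target came next, at 2% by 2.50 min and 9% by 4.00 min. From 4.00 min to 10.0 min starting material fell by 0.0233 min⁻¹ of the charge and target rose by 0.0267 min⁻¹. Dividing one rate by the other removes time and leaves 1.15, so the two ran nearly level. The last rung I read is using up the summer charge at that rate, about 42.9 min, which is longer than the asked 15 min, so I expected the new flask, with the same catalyst loading, to be still on the level stretch.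

Over those summer readings the mean gap divided by the catalyst loading gave 64.3%. This is the held share, the points of gap per point of catalyst loading, a reading of the catalyst sitting in its intermediates, its resting states. The late midnight readings gave 60.0% and the late spring readings 42.9%. I carried the summer figure, which has the new flask's loading but not its concentration, and so reckoned target in the flask about 9 percentage points below the part reacted.

The forecast gave 43% reacted (37% to 50%), on the ground that “the rate is near zero order”, and 70% of the unused partner free (35% to 95%), which it called a guess.

The flask gave 37.9% reacted and 81.5% free. Its target stood at 28.7%, and the held share on 14 mol% takes 37.9% down to 28.9%.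

    starting material + free catalyst → catalyst intermediate A (k = 0.0190 M⁻¹ s⁻¹)
    partner + catalyst intermediate A → catalyst intermediate B (k = 0.360 M⁻¹ s⁻¹)
    catalyst intermediate B → released group + catalyst intermediate C (k = 0.0130 s⁻¹)
    catalyst intermediate C ⇌ free catalyst + target (K = 0.160 M, k = 0.0110 s⁻¹)
    partner + released group ⇌ idle adduct, settled at all times (K = 1.90 M⁻¹)

A neighbour flask, the same but with 35 mol% of free catalyst, reacted 69.9%, the held share takes that down to 47.4%, and its target stood at 46.5%.

(The numbers in the tables were generated by integration on assumed constants; noise was put on by code.)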